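**Strategy.** Everything rests on opening the cyclohexane ring (C2–C7) at C7–C8 and C1–C2 (numbering: C1 benzylic CH2, ring C2–C7, chain C8–C15). Quaternary C7 lies β and benzylated C2 α to C3, whose exocyclic methylene is a masked ketone, and C6 carries a heteroatom: the ring is a 4-oxygenated 3-methylcyclohex-2-enone in disguise. In one operation, copper-catalysed conjugate addition of a dioxolanylethyl Grignard reagent anti to the C6 silyl ether, then benzylation of the regiodefined enolate, forms both bonds and sets C7 and C2. The precursor is enantiopure (S)-3-methyl-4-(triethylsilyloxy)cyclohex-2-enone. Afterwards C6–O is exchanged for the equatorial bromide and the C10 aldehyde is grown into the chain that closes the 15-membered lactone.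

Key step: step 8

**Remarks**
- Numbering: C3 = methylidene carbon, C6 = CHBr, C7 = quaternary carbon, C10/C11 = epoxide, C14 = lactone carbinol, C15 = C(CH3)2OH. Ar = 5-(methoxycarbonyl)-2-(triisopropylsilyloxy)phenyl.
- Protecting groups: C6–O is a TES ether and the phenol a TIPS ether, so that C6–O can be freed with buffered HF·pyridine while the aryl ether lasts to the final step.
- Assumption: the lipase in step 3 follows the Kazlauskas model (R alcohol acylated, S alcohol left); if its preference is the reverse, the S acetate is methanolysed to 5 instead.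

**Route**

Step 1
Reactants: 1 3-methylcyclohex-2-en-1-one
Product: 2 3-methyl-1-(trimethylsilyloxy)cyclohexa-1,3-diene
Conditions: TMSCl, NaI, Et3N, MeCN, rt
Reagents that add atoms: chlorotrimethylsilane, C[Si](C)(C)Cl
Why: In situ TMSI with Et3N silylates the enone under equilibrating conditions, which should give mainly the linear endocyclic dienol ether (thermodynamic silyl dienol ether formation).

Step 2
Reactants: 2 3-methyl-1-(trimethylsilyloxy)cyclohexa-1,3-diene
Product: 4 rac-4-hydroxy-3-methylcyclohex-2-en-1-one, via epoxy enol ether 3 (not isolated)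
Conditions: mCPBA, NaHCO3, CH2Cl2, −20 °C; then 1 M HCl, THF
Reagents that add atoms: meta-chloroperbenzoic acid, OOC(=O)c1cccc(Cl)c1
Why: Vinylogous Rubottom oxidation: the peracid epoxidises the electron-rich distal C=C of the dienol ether, and acid opens the epoxide with loss of silicon to the racemic γ-hydroxy enone.

Step 3
Reactants: 4 rac-4-hydroxy-3-methylcyclohex-2-en-1-one
Product: 5 (S)-4-hydroxy-3-methylcyclohex-2-en-1-one
Conditions: Amano lipase PS, vinyl acetate, MTBE, 30 °C, run just past half conversion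
Reagents that add atoms: none
Why: Lipase kinetic resolution by enantioselective acyl transfer: the R alcohol (substituted alkene as the large group) should be acetylated and the S alcohol recovered, so the carbinol centre is selected, not created.

Step 4
Reactants: 5 (S)-4-hydroxy-3-methylcyclohex-2-en-1-one
Product: 6 (S)-3-methyl-4-(triethylsilyloxy)cyclohex-2-en-1-one
Conditions: TESCl, imidazole, CH2Cl2, 0 °C
Reagents that add atoms: chlorotriethylsilane, CC[Si](Cl)(CC)CC
Why: Standard silylation of the secondary allylic alcohol under mild base that does not isomerise the γ-hydroxy enone.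

Step 5
Reactants: 7 2-(2-bromoethyl)-1,3-dioxolane
Product: 8 [2-(1,3-dioxolan-2-yl)ethyl]magnesium bromide
Conditions: Mg, THF, 20–25 °C
Reagents that add atoms: magnesium, [Mg]
Why: Grignard formation by magnesium insertion, kept below 30 °C because this β-acetal Grignard reagent decomposes on warming.

Step 6
Reactants: 9 methyl 4-hydroxy-3-methylbenzoate
Product: 10 methyl 3-methyl-4-(triisopropylsilyloxy)benzoate
Conditions: TIPSCl, imidazole, DMF, rt
Reagents that add atoms: chlorotriisopropylsilane, CC(C)[Si](Cl)(C(C)C)C(C)C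
Why: Phenol silylation; the TIPS ether is chosen because it withstands organometallic, acidic and mildly basic steps up to the final fluoride cleavage.

Step 7
Reactants: 10 methyl 3-methyl-4-(triisopropylsilyloxy)benzoate
Product: 11 methyl 3-(bromomethyl)-4-(triisopropylsilyloxy)benzoate
Conditions: NBS, AIBN, PhCF3, 85 °C
Reagents that add atoms: N-bromosuccinimide, O=C1CCC(=O)N1Br
Why: Wohl–Ziegler radical bromination at the only benzylic methyl group of an arene deactivated toward ring bromination by the ester.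

Step 8
Reactants: 6 (S)-3-methyl-4-(triethylsilyloxy)cyclohex-2-en-1-one; 8 [2-(1,3-dioxolan-2-yl)ethyl]magnesium bromide; 11 methyl 3-(bromomethyl)-4-(triisopropylsilyloxy)benzoate
Product: 14 methyl 3-{[(1S,2S,3S)-2-[2-(1,3-dioxolan-2-yl)ethyl]-2-methyl-6-oxo-3-(triethylsilyloxy)cyclohexyl]methyl}-4-(triisopropylsilyloxy)benzoate, via TMS enol ether 12 (not isolated), via lithium enolate 13 (not isolated)
Conditions: 8, CuBr·SMe2 (cat.), TMSCl, HMPA, THF, −78 °C; Et3N, pentane, filter, evaporate; MeLi, THF, 0 °C; 11, DMPU, −78 → 0 °C; DBU, toluene, 60 °C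
Reagents that add atoms: none
Why: Copper-catalysed, TMSCl-accelerated conjugate addition of 8 to the β,β-disubstituted enone 6 gives silyl enol ether 12 with the enolate fixed between C2 and C3; MeLi releases lithium enolate 13, which is C-benzylated at C2 by 11, the closest known type being tandem cuprate addition–enolate alkylation of 4-silyloxycyclohexenones. No ring is closed. C7 is set by the C6 silyl ether: A(1,2) strain with the C7 methyl holds OTES pseudoaxial and the copper reagent attacks axially on the opposite face, giving 7S. C2 is not left to kinetic control: DBU equilibration through the C3 enolate should favour the isomer with benzyl, C8 chain and OTES all equatorial (2S here, the target arrangement), and the minor epimer can be resubmitted. The step needs C2 (not C4) regiocontrol and mono-alkylation, secured because the enolate arises only by conjugate addition, is stored as the silyl enol ether and meets a reactive benzylic bromide at low temperature before proton transfer.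

Step 9
Reactants: 14 key ketone (2S,6S,7S)
Product: 15 C3 ethylene ketal of 14 (2S,6S,7S)
Conditions: (TMSOCH2)2, TMSOTf (cat.), CH2Cl2, −78 → −20 °C; pyridine
Reagents that add atoms: 1,2-bis(trimethylsilyloxy)ethane, C[Si](C)(C)OCCO[Si](C)(C)C
Why: Noyori ketalisation works on hindered ketones under aprotic low-temperature conditions that leave the TES ether, the C10 acetal and C2 untouched, and it masks C3 so that the two ring carbonyls are never free together.

Step 10
Reactants: 15 C3 ethylene ketal (2S,6S,7S)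
Product: 16 C6 alcohol (2S,6S,7S), equatorial OH
Conditions: HF·pyridine, pyridine, THF, 0 °C → rt
Reagents that add atoms: none
Why: Pyridine-buffered acidic fluoride cleaves the alkyl TES ether while the aryl TIPS ether and both dioxolanes persist, and the buffering keeps the freed C6 hydroxyl from exchanging into the C10 acetal.

Step 11
Reactants: 16 C6 alcohol (2S,6S,7S)
Product: 17 C6 ketone (2S,7S)
Conditions: Dess–Martin periodinane, NaHCO3, CH2Cl2, rt
Reagents that add atoms: none
Why: Dess–Martin oxidation of a hindered secondary alcohol under buffered, non-epimerising conditions; the C6 stereocentre has done its directing work and is deliberately erased.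

Step 12
Reactants: 17 C6 ketone (2S,7S)
Product: 18 C5=C6 enol triflate (2S,7S)
Conditions: KHMDS, THF, −78 °C; PhNTf2
Reagents that add atoms: N-phenylbis(trifluoromethanesulfonimide), O=S(=O)(N(c1ccccc1)S(=O)(=O)C(F)(F)F)C(F)(F)F
Why: The C6 ketone can enolise only toward C5 because C7 is quaternary, so enolate O-triflation gives a single enol triflate, and the benzoate has no α-hydrogen.

Step 13
Reactants: 18 C5=C6 enol triflate (2S,7S)
Product: 19 C5=C6 vinyl bromide (2S,7S)
Conditions: Ni(OAc)2·4H2O (cat.), cod, Zn (cat.), LiBr, DMA/THF, rt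
Reagents that add atoms: lithium bromide, [Li+].[Br-]
Why: Nickel-catalysed triflate–halide exchange of enol triflates (oxidative addition, halide exchange, C–Br reductive elimination) proceeds at room temperature and tolerates ester, acetals and silyl ether.

Step 14
Reactants: 19 C5=C6 vinyl bromide (2S,7S)
Product: 20 equatorial C6 bromide (2S,6S,7S), both carbonyls as dioxolanes
Conditions: Mn(dpm)3 (cat.), PhSiH3, TBHP, i-PrOH, rt
Reagents that add atoms: none
Why: Metal-hydride hydrogen-atom-transfer hydrogenation of a haloalkene: H adds to C5, and the C6 α-bromo radical takes its second hydrogen axially on the face opposite the axial C7 methyl, so bromine ends equatorial (6S) and is retained, unlike under Pd/H2.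

Step 15
Reactants: 20 equatorial C6 bromide (2S,6S,7S)
Product: 21 methyl 3-{[(1S,2S,3S)-3-bromo-2-methyl-6-oxo-2-(3-oxopropyl)cyclohexyl]methyl}-4-(triisopropylsilyloxy)benzoate
Conditions: 1 M HCl, THF, rt
Reagents that add atoms: water, O
Why: Acetal hydrolysis frees the C3 ketone (strained ketal) and the C10 aldehyde; aryl TIPS ether, methyl ester and neopentyl-type bromide are acid-stable, and the mild conditions should not enolise the hindered C2.

Step 16
Reactants: 21 bromo keto aldehyde (2S,6S,7S)
Product: 22 C10 isopropenyl carbinol with C3 ketone (2S,6S,7S; both C10 epimers)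
Conditions: isopropenylmagnesium bromide, THF, −78 °C
Reagents that add atoms: isopropenylmagnesium bromide, CC(=C)[Mg]Br
Why: Chemoselective Grignard 1,2-addition, the aldehyde reacting far faster at −78 °C than the hindered C3 ketone or the ester; the C10 configuration is immaterial because C10 becomes sp2 in step 19.

Step 17
Reactants: 22 C10 isopropenyl carbinol with C3 ketone
Product: 23 methyl 3-{[(1R,2S,3S)-3-bromo-2-(3-hydroxy-4-methylpent-4-en-1-yl)-2-methyl-6-methylidenecyclohexyl]methyl}-4-(triisopropylsilyloxy)benzoate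
Conditions: Ph3PCH3Br, KOtBu, THF, 0 °C → rt
Reagents that add atoms: methyltriphenylphosphonium bromide, C[P+](c1ccccc1)(c1ccccc1)c1ccccc1.[Br-]
Why: Wittig methylenation with excess ylide tolerates the C10 alkoxide, installs the exocyclic alkene and ends the enolisability of C2, whose hindered α-hydrogen should not exchange under these conditions.

Step 18
Reactants: 24 3-hydroxy-3-methylbutan-2-one
Product: 25 3,3-dimethoxy-2-methylbutan-2-ol
Conditions: HC(OMe)3, MeOH, TsOH (cat.), rt
Reagents that add atoms: trimethyl orthoformate, COC(OC)OC; methanol, CO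
Why: Acid-catalysed ketalisation driven by the orthoformate as water scavenger gives the dimethyl ketal of the α-hydroxy ketone.

Step 19
Reactants: 23 methylene allylic alcohol (2R,6S,7S); 25 3,3-dimethoxy-2-methylbutan-2-ol
Product: 28 (10E)-hydroxy ketone (2R,6S,7S) with C14 ketone and C15 tertiary alcohol, via mixed ketal 26 (not isolated), via allyl vinyl ether 27 (not isolated)
Conditions: 25 (excess), 2,4-dinitrophenol (cat.), toluene, 110 °C, MeOH distilled off
Reagents that add atoms: none
Why: Olefinic ketal Claisen rearrangement (Johnson–Faulkner): acid-catalysed exchange and loss of methanol give the allyl vinyl ether, and the chair [3,3] shift with the C9 chain equatorial, enforced by the bulky C(CH3)2OH group on the vinyl carbon, should give the E C10=C11 alkene while forming C12–C13 and unveiling the C14 ketone.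

Step 20
Reactants: 28 (10E)-hydroxy ketone
Product: 29 C15 trimethylsilyl ether of 28
Conditions: 1-(trimethylsilyl)imidazole, CH2Cl2, rt
Reagents that add atoms: 1-(trimethylsilyl)imidazole, C[Si](C)(C)n1ccnc1
Why: Base-free silylation of the tertiary α-hydroxyl removes a free OH that would otherwise deliver borane to the neighbouring ketone intramolecularly and erode reagent control.

Step 21
Reactants: 29 C15 trimethylsilyl ether ketone
Product: 31 (10E,14S)-14,15-diol methyl ester (2R,6S,7S), via silyl ether alcohol 30 (not isolated)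
Conditions: (R)-Me-CBS, catecholborane, toluene, −78 → −30 °C; MeOH; HF·pyridine, pyridine, THF, 0 °C
Reagents that add atoms: none
Why: Corey–Bakshi–Shibata reduction: the (R)-oxazaborolidine binds the ketone with the bulky C15 group as the large substituent and delivers hydride to give 14S by reagent control, catecholborane at low temperature spares the alkenes, and buffered HF·pyridine removes the TMS group.

Step 22
Reactants: 31 (10E,14S)-diol methyl ester
Product: 32 (10E,14S)-diol seco acid
Conditions: Me3SnOH, 1,2-dichloroethane, 80 °C; aq. KHSO4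
Reagents that add atoms: trimethyltin hydroxide, C[Sn](C)(C)O
Why: Trimethyltin hydroxide hydrolyses methyl esters under near-neutral conditions through the stannyl ester, so the base-labile aryl TIPS ether, the alkyl bromide and the alkenes should survive.

Step 23
Reactants: 32 (10E,14S)-diol seco acid
Product: 34 15-membered macrolactone (2R,6S,7S,10E,14S) with aryl TIPS ether and free C15–OH, via mixed anhydride 33 (not isolated)
Conditions: 2,4,6-trichlorobenzoyl chloride, Et3N, THF, rt; slow addition to DMAP, toluene, 80 °C (about 1 mM)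
Reagents that add atoms: none
Why: Yamaguchi macrolactonisation: the acyl pyridinium formed from the mixed anhydride is captured at high dilution by the secondary C14 hydroxyl (the tertiary C15 hydroxyl does not acylate), closing the lactone with retention at C14.

Step 24
Reactants: 34 macrolactone (10E)
Product: 35 (10S,11S)-epoxy macrolactone with aryl TIPS ether
Conditions: ent-Shi ketone (L-fructose-derived), Oxone, K2CO3, Bu4NHSO4, MeCN/DMM, aq. borate buffer pH 10.5, 0 °C
Reagents that add atoms: potassium peroxymonosulfate (Oxone), [K+].[O-]S(=O)(=O)OO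
Why: Shi epoxidation: the chiral dioxirane transfers oxygen through a spiro transition state to the electron-rich trisubstituted C10=C11 alkene in preference to the hindered 1,1-disubstituted exocyclic alkene, and this catalyst enantiomer should give the 10S,11S epoxide.

Step 25
Reactants: 35 (10S,11S)-epoxy macrolactone with aryl TIPS ether
Product: 36 Bromophycolide F
Conditions: TBAF, AcOH, THF, 0 °C
Reagents that add atoms: none
Why: Fluoride cleavage of the aryl silyl ether, buffered with acetic acid so that lactone, epoxide and bromide are not exposed to free phenoxide or base, releases the phenol.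

**Compound list**

1 | 3-methylcyclohex-2-en-1-one | CC1=CC(=O)CCC1 | starting material
2 | 3-methyl-1-(trimethylsilyloxy)cyclohexa-1,3-diene | C[Si](C)(C)OC1=CC(C)=CCC1 | intermediate
3 | rac-1-methyl-3-(trimethylsilyloxy)-7-oxabicyclo[4.1.0]hept-2-ene (epoxy enol ether, formed in situ) | C[Si](C)(C)OC1=CC2(C)OC2CC1 | intermediate
4 | rac-4-hydroxy-3-methylcyclohex-2-en-1-one | CC1=CC(=O)CCC1O | intermediate
5 | (S)-4-hydroxy-3-methylcyclohex-2-en-1-one | O=C1CC[C@H](O)C(C)=C1 | intermediate
6 | (S)-3-methyl-4-(triethylsilyloxy)cyclohex-2-en-1-one | O=C1CC[C@H](O[Si](CC)(CC)CC)C(C)=C1 | intermediate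
7 | 2-(2-bromoethyl)-1,3-dioxolane | BrCCC1OCCO1 | starting material
8 | [2-(1,3-dioxolan-2-yl)ethyl]magnesium bromide | Br[Mg]CCC1OCCO1 | intermediate
9 | methyl 4-hydroxy-3-methylbenzoate | COC(=O)c1ccc(O)c(C)c1 | starting material
10 | methyl 3-methyl-4-(triisopropylsilyloxy)benzoate | COC(=O)c1ccc(O[Si](C(C)C)(C(C)C)C(C)C)c(C)c1 | intermediate
11 | methyl 3-(bromomethyl)-4-(triisopropylsilyloxy)benzoate | COC(=O)c1ccc(O[Si](C(C)C)(C(C)C)C(C)C)c(CBr)c1 | intermediate
12 | (3S,4S)-3-[2-(1,3-dioxolan-2-yl)ethyl]-3-methyl-4-(triethylsilyloxy)-1-(trimethylsilyloxy)cyclohex-1-ene (formed in situ) | C[Si](C)(C)OC1=C[C@](C)(CCC2OCCO2)[C@@H](O[Si](CC)(CC)CC)CC1 | intermediate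
13 | lithium (3S,4S)-3-[2-(1,3-dioxolan-2-yl)ethyl]-3-methyl-4-(triethylsilyloxy)cyclohex-1-en-1-olate (formed in situ) | [Li]OC1=C[C@](C)(CCC2OCCO2)[C@@H](O[Si](CC)(CC)CC)CC1 | intermediate
14 | methyl 3-{[(1S,2S,3S)-2-[2-(1,3-dioxolan-2-yl)ethyl]-2-methyl-6-oxo-3-(triethylsilyloxy)cyclohexyl]methyl}-4-(triisopropylsilyloxy)benzoate (route numbering 2S,6S,7S) | O=C1CC[C@H](O[Si](CC)(CC)CC)[C@@](C)(CCC2OCCO2)[C@@H]1Cc1cc(C(=O)OC)ccc1O[Si](C(C)C)(C(C)C)C(C)C | intermediate
15 | 14 with the C3 ketone as spiro-1,3-dioxolane (2S,6S,7S) | C12(OCCO1)CC[C@H](O[Si](CC)(CC)CC)[C@@](C)(CCC3OCCO3)[C@@H]2Cc2cc(C(=O)OC)ccc2O[Si](C(C)C)(C(C)C)C(C)C | intermediate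
16 | 15 with free equatorial C6–OH (2S,6S,7S) | C12(OCCO1)CC[C@H](O)[C@@](C)(CCC3OCCO3)[C@@H]2Cc2cc(C(=O)OC)ccc2O[Si](C(C)C)(C(C)C)C(C)C | intermediate
17 | C6 ketone, C3 and C10 as dioxolanes (2S,7S) | C12(OCCO1)CCC(=O)[C@@](C)(CCC3OCCO3)[C@@H]2Cc2cc(C(=O)OC)ccc2O[Si](C(C)C)(C(C)C)C(C)C | intermediate
18 | C5=C6 enol triflate (2S,7S) | C12(OCCO1)CC=C(OS(=O)(=O)C(F)(F)F)[C@@](C)(CCC3OCCO3)[C@@H]2Cc2cc(C(=O)OC)ccc2O[Si](C(C)C)(C(C)C)C(C)C | intermediate
19 | C5=C6 vinyl bromide (2S,7S) | C12(OCCO1)CC=C(Br)[C@@](C)(CCC3OCCO3)[C@@H]2Cc2cc(C(=O)OC)ccc2O[Si](C(C)C)(C(C)C)C(C)C | intermediate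
20 | equatorial C6 bromide, C3 and C10 as dioxolanes (2S,6S,7S) | C12(OCCO1)CC[C@H](Br)[C@@](C)(CCC3OCCO3)[C@@H]2Cc2cc(C(=O)OC)ccc2O[Si](C(C)C)(C(C)C)C(C)C | intermediate
21 | methyl 3-{[(1S,2S,3S)-3-bromo-2-methyl-6-oxo-2-(3-oxopropyl)cyclohexyl]methyl}-4-(triisopropylsilyloxy)benzoate | O=C1CC[C@H](Br)[C@@](C)(CCC=O)[C@@H]1Cc1cc(C(=O)OC)ccc1O[Si](C(C)C)(C(C)C)C(C)C | intermediate
22 | 21 with isopropenyl added to C10 (secondary allylic alcohol, both C10 epimers), C3 ketone (2S,6S,7S) | O=C1CC[C@H](Br)[C@@](C)(CCC(O)C(C)=C)[C@@H]1Cc1cc(C(=O)OC)ccc1O[Si](C(C)C)(C(C)C)C(C)C | intermediate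
23 | methyl 3-{[(1R,2S,3S)-3-bromo-2-(3-hydroxy-4-methylpent-4-en-1-yl)-2-methyl-6-methylidenecyclohexyl]methyl}-4-(triisopropylsilyloxy)benzoate (2R,6S,7S) | C=C1CC[C@H](Br)[C@@](C)(CCC(O)C(C)=C)[C@@H]1Cc1cc(C(=O)OC)ccc1O[Si](C(C)C)(C(C)C)C(C)C | intermediate
24 | 3-hydroxy-3-methylbutan-2-one | CC(=O)C(C)(C)O | starting material
25 | 3,3-dimethoxy-2-methylbutan-2-ol | COC(C)(OC)C(C)(C)O | intermediate
26 | mixed methyl ketal of 23 at C10–O with the 3-hydroxy-3-methylbutan-2-one unit (formed in situ) | C=C1CC[C@H](Br)[C@@](C)(CCC(OC(C)(OC)C(C)(C)O)C(C)=C)[C@@H]1Cc1cc(C(=O)OC)ccc1O[Si](C(C)C)(C(C)C)C(C)C | intermediate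
27 | allyl vinyl ether: C10–O–C(=CH2)–C(CH3)2OH (formed in situ) | C=C1CC[C@H](Br)[C@@](C)(CCC(OC(=C)C(C)(C)O)C(C)=C)[C@@H]1Cc1cc(C(=O)OC)ccc1O[Si](C(C)C)(C(C)C)C(C)C | intermediate
28 | hydroxy ketone: C7 side chain (3E)-8-hydroxy-4,8-dimethyl-7-oxonon-3-en-1-yl (2R,6S,7S,10E) | C=C1CC[C@H](Br)[C@@](C)(CC/C=C(\C)CCC(=O)C(C)(C)O)[C@@H]1Cc1cc(C(=O)OC)ccc1O[Si](C(C)C)(C(C)C)C(C)C | intermediate
29 | 28 with C15–OSiMe3 | C=C1CC[C@H](Br)[C@@](C)(CC/C=C(\C)CCC(=O)C(C)(C)O[Si](C)(C)C)[C@@H]1Cc1cc(C(=O)OC)ccc1O[Si](C(C)C)(C(C)C)C(C)C | intermediate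
30 | (14S)-alcohol with C15–OSiMe3 (formed in situ) | C=C1CC[C@H](Br)[C@@](C)(CC/C=C(\C)CC[C@@H](C(C)(C)O[Si](C)(C)C)O)[C@@H]1Cc1cc(C(=O)OC)ccc1O[Si](C(C)C)(C(C)C)C(C)C | intermediate
31 | diol methyl ester: C7 side chain (3E,7S)-7,8-dihydroxy-4,8-dimethylnon-3-en-1-yl (2R,6S,7S,10E,14S) | C=C1CC[C@H](Br)[C@@](C)(CC/C=C(\C)CC[C@@H](C(C)(C)O)O)[C@@H]1Cc1cc(C(=O)OC)ccc1O[Si](C(C)C)(C(C)C)C(C)C | intermediate
32 | seco acid: 31 with CO2H in place of CO2Me | C=C1CC[C@H](Br)[C@@](C)(CC/C=C(\C)CC[C@@H](C(C)(C)O)O)[C@@H]1Cc1cc(C(=O)O)ccc1O[Si](C(C)C)(C(C)C)C(C)C | intermediate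
33 | mixed anhydride of 32 with 2,4,6-trichlorobenzoic acid (formed in situ) | C=C1CC[C@H](Br)[C@@](C)(CC/C=C(\C)CC[C@@H](C(C)(C)O)O)[C@@H]1Cc1cc(C(=O)OC(=O)c2c(Cl)cc(Cl)cc2Cl)ccc1O[Si](C(C)C)(C(C)C)C(C)C | intermediate
34 | 15-membered macrolactone (C14–O to benzoyl carbon), aryl TIPS ether, free C15–OH (2R,6S,7S,10E,14S) | C=C1CC[C@H](Br)[C@@]2(C)CC/C=C(\C)CC[C@@H](C(C)(C)O)OC(=O)c3ccc(O[Si](C(C)C)(C(C)C)C(C)C)c(c3)C[C@H]12 | intermediate
35 | (10S,11S)-epoxide of 34 (2R,6S,7S,10S,11S,14S) | C=C1CC[C@H](Br)[C@@]2(C)CC[C@@H]3O[C@@]3(C)CC[C@@H](C(C)(C)O)OC(=O)c3ccc(O[Si](C(C)C)(C(C)C)C(C)C)c(c3)C[C@H]12 | intermediate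
36 | Bromophycolide F (2R,6S,7S,10S,11S,14S) | C=C1CC[C@H](Br)[C@@]2(C)CC[C@@H]3O[C@@]3(C)CC[C@@H](C(C)(C)O)OC(=O)c3ccc(O)c(c3)C[C@H]12 | target

**Step count and risks**

Total steps: 25. Longest linear sequence: 21 steps (steps 1–4, 8–17, 19–25).

Steps most likely to fail:

1. Step 8. C-benzylation of the hindered C2 enolate may lose out to proton transfer and O-alkylation. The alkylation may also place benzyl anti to the C7 methyl, so that C2 depends on an equilibration whose bias toward the all-equatorial isomer could be modest. Fallback: the conjugate addition is stopped at silyl enol ether 12, isolated by the non-aqueous work-up. MeLi regenerates enolate 13, which is added at −78 °C to methyl 3-formyl-4-(triisopropylsilyloxy)benzoate F2, prepared from commercial methyl 3-formyl-4-hydroxybenzoate F1 with TIPSCl and imidazole, to give the aldol adduct F3. MsCl/Et3N followed by DBU dehydrates it to the benzylidene ketone F4. Hydrogenation (H2, Pd/C, EtOAc) of the exocyclic C1=C2 bond, with hydrogen arriving at C2 on the face away from the axial C7 methyl, rejoins the route at ketone 14. The aldehyde cannot transfer a proton to the enolate, and C2 is then set by hydrogen delivery instead of by equilibration.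

2. Step 14. Hydrogen may be delivered to the wrong face of the C6 radical, or bromine may be lost reductively. Fallback: from ketone 17, K-Selectride (THF, −78 °C) should give the axial C6 alcohol F5, and Appel bromination (CBr4, PPh3) displaces it with inversion to the equatorial bromide, rejoining the route at 20. This trades the radical step for an SN2 step at a neopentyl-type centre, which is known on 3-hydroxy-4,4-dimethyl terpenoid rings but is prone to elimination.

3. Step 24. The conformation of the macrocycle may override the facial preference of the chiral dioxirane, and the exocyclic alkene may be over-oxidised. Fallback: the epoxide is installed before ring closure, under reagent control alone. Diol ester 31 is epoxidised under the same Shi conditions to the epoxy diol ester F6, kept base-buffered so that the C14 hydroxyl does not open the epoxide. Me3SnOH then gives the epoxy seco acid F7, and Yamaguchi lactonisation through the mixed anhydride F8 rejoins the route at 35.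

**Further compounds**

F1 | step 8 | methyl 3-formyl-4-hydroxybenzoate | COC(=O)c1ccc(O)c(C=O)c1
F2 | step 8 | methyl 3-formyl-4-(triisopropylsilyloxy)benzoate | COC(=O)c1ccc(O[Si](C(C)C)(C(C)C)C(C)C)c(C=O)c1
F3 | step 8 | aldol adduct: 14 with CH(OH) in place of the benzylic CH2 (C1 and C2 epimers) | O=C1CC[C@H](O[Si](CC)(CC)CC)[C@@](C)(CCC2OCCO2)C1C(O)c1cc(C(=O)OC)ccc1O[Si](C(C)C)(C(C)C)C(C)C
F4 | step 8 | benzylidene ketone: C1=C2 alkene, C3 ketone (6S,7S) | O=C1CC[C@H](O[Si](CC)(CC)CC)[C@@](C)(CCC2OCCO2)C1=Cc1cc(C(=O)OC)ccc1O[Si](C(C)C)(C(C)C)C(C)C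
F5 | step 14 | axial C6 alcohol, C6 epimer of 16 (2S,6R,7S) | C12(OCCO1)CC[C@@H](O)[C@@](C)(CCC3OCCO3)[C@@H]2Cc2cc(C(=O)OC)ccc2O[Si](C(C)C)(C(C)C)C(C)C
F6 | step 24 | (10S,11S)-epoxy diol methyl ester, open chain | C=C1CC[C@H](Br)[C@@](C)(CC[C@@H]2O[C@@]2(C)CC[C@@H](C(C)(C)O)O)[C@@H]1Cc1cc(C(=O)OC)ccc1O[Si](C(C)C)(C(C)C)C(C)C
F7 | step 24 | (10S,11S)-epoxy diol seco acid | C=C1CC[C@H](Br)[C@@](C)(CC[C@@H]2O[C@@]2(C)CC[C@@H](C(C)(C)O)O)[C@@H]1Cc1cc(C(=O)O)ccc1O[Si](C(C)C)(C(C)C)C(C)C
F8 | step 24 | mixed anhydride of F7 with 2,4,6-trichlorobenzoic acid | C=C1CC[C@H](Br)[C@@](C)(CC[C@@H]2O[C@@]2(C)CC[C@@H](C(C)(C)O)O)[C@@H]1Cc1cc(C(=O)OC(=O)c2c(Cl)cc(Cl)cc2Cl)ccc1O[Si](C(C)C)(C(C)C)C(C)C
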